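Compound numbers used throughout: **1** hydroxy ketone, **2** methoxy ketone, **3** sulfonohydrazide, **4** hydrazone, **5** cyclobutanone, **6** vinyllithium, **7** vinylcyclobutanol, **8** (S)-cyclopentanone, **9** potassium enolate, **10** enol triflate, **11** cyclopentene methyl ether, **12** cyclopentenyl phenol, **13** and **14** zinc phenoxides, **15** bicyclic phenol, **16** target.

## Analysis of the target

Target **16** is a 2,4-dibromo-3-methylphenol that carries a 1,2-dimethylbicyclo[3.1.0]hexan-2-yl group at its 6-position. The bicycle is numbered here C1 (quaternary, bearing the aryl ring and a methyl), C2 and C3 (ring CH2), C4 (cyclopropane CH), C5 (cyclopropane CH2) and C6 (methyl-bearing fusion carbon). The five-membered ring is C1–C2–C3–C4–C6 and the three-membered ring is C4–C5–C6.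

There are three contiguous stereocentres: C1 and C6, both quaternary and adjacent, and C4. The cis fusion ties C4 to C6, so only two elements are independent: the absolute configuration at C1, and the face of the five-membered ring that carries C5. Reading the SMILES, the aryl ring and C5 lie on the same face and both methyl groups on the other; the descriptors are (1S,2R,5R) in the systematic numbering of the bicycle.

The free phenol OH sits within reach of C6, so acid can open the C5–C6 bond and close a dihydrobenzofuran. Phenol and cyclopropane should therefore coexist only at the end and under non-acidic conditions. The aryl bromides would not survive organolithium, Grignard or low-valent metal steps, so they are introduced last.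

The difficulty is a benzylic all-carbon quaternary centre (C1) as one enantiomer, next to a second quaternary carbon, with the cyclopropane on the more hindered, aryl-bearing face. The strategy rests on one feature: C1 is benzylic, fully substituted, and bonded to C2 and to C6. With C6 as a carbonyl carbon, this is the pattern left when a ring CH2 of a cyclobutanol shifts onto a neighbouring aryl-stabilised cationic carbon. The resulting ketone can enolise only toward C4.

## Retrosynthetic reasoning

**C–Br bonds.** The two C–Br bonds of **16** are cut first, back to phenol **15**. The OH group activates exactly the two positions that carry bromine (para, and the one free ortho position), so a late electrophilic bromination needs no extra directing element. It also keeps the halogens away from every organometallic step.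

**Cyclopropane.** In **15** the bonds C4–C5 and C6–C5 are cut, removing C5 as a one-carbon unit and leaving the C4=C6 alkene of phenol **12**. C5 must enter on the face occupied by the aryl ring, which is the more hindered one, so the forward step needs delivery from a group on that ring. The phenol oxygen, as its zinc phenoxide (**13**, then **14**), is the only available handle. The free phenol is therefore unmasked before this step and not after.

**O–CH3 bond.** Phenol **12** is traced to its methyl ether **11**. The oxygen has to be capped through the organolithium, strong-acid, enolate and Grignard steps, and a methyl ether survives all of them. It is removed while the molecule is still a simple alkene, under basic conditions.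

**C6–CH3 bond.** Alkene **11** is cut at the bond between C6 and its methyl group, giving enol triflate **10** and, behind it, ketone **8** through enolate **9**. Cutting here places the double bond unambiguously, because **8** has α-hydrogens only at C4. A route through a tertiary alcohol and dehydration would instead pass close to a cation next to the benzylic quaternary carbon.

**C1–C2 bond (key disconnection).** Ketone **8** is cut at C1–C2 and the bond is reconnected to the carbonyl carbon, giving the achiral vinylcyclobutanol **7**. This is where the ring and the C1 stereocentre are made together. The forward reaction must protonate the alkene so that charge develops at C1, let a cyclobutane CH2 migrate to it, and distinguish the two faces of C1 with a chiral Brønsted acid. What is gained is an achiral, three-step precursor, with the whole stereochemical burden on one catalytic step.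

**C–C bond to the cyclobutane.** Alcohol **7** is cut between the carbinol carbon and the vinyl carbon, giving cyclobutanone **5** and vinyllithium **6**. The vinyllithium comes from hydrazone **4**, which is the condensation product of ketone **2** and hydrazide **3**. Ketone **2** is the O-methyl ether of commercial **1**.

## Alternatives that were turned down

**Alternative 1: both cyclopropane bonds at C6 from a carbenoid.**
- Disconnection: C6–C4 and C6–C5. The acyclic α-diazo ester **A2** already carries the C1 quaternary centre and ends in the C4=C5 vinyl group.
- Forward key step: Rh2(OAc)4 or the chiral Rh2(S-PTTL)4 (divalent rhodium) generates a carbenoid at C6 that adds to the alkene, giving bicyclic ester **A1**.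
- For: the five-membered ring, the cyclopropane and the C4 and C6 stereocentres arise in one step. C1 has no hydrogen, so a 1,2-hydride shift of the carbenoid is excluded. The cyclopropane is made under neutral conditions with the phenol still capped.
- Against: C1 must already be a single enantiomer in an acyclic precursor, and a diazo group must be installed beside that hindered centre. The relation between C1 and the new ring depends only on which of aryl or methyl sits pseudo-axial in the closing tether, a small difference that a chiral catalyst does not address. The electron-rich arene can intercept the carbenoid. The ester on C6 must then be reduced to a methyl group at a neopentyl, cyclopropylcarbinyl position, which costs about three steps and risks rearrangement.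
- Comparison: on bond-forming economy in one step, and on forming the cyclopropane without a free phenol, **A1** is the stronger plan. The chosen route offers C1 set catalytically from an achiral alcohol and no functional group to remove at C6.

**Alternative 2: both methyl groups by conjugate addition and enolate trapping.**
- Disconnection: C1–CH3 and C6–CH3. The substrate is the cyclic alkylidene β-keto ester **A4** (aryl on C1, ester on C6, ketone at C4).
- Forward key step: MeMgBr with CuBr·SMe2 (monovalent copper) and a chiral ferrocenyl diphosphine adds methyl at C1, and the magnesium enolate is C-methylated at C6 with MeI, giving **A3**.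
- For: both quaternary carbons are made in one flask. The C6 methyl should enter anti to the aryl ring, which is the target's relation, and the ester carbon is the future C5. This control of C6 does not depend on a directing group and is stronger than in the chosen route.
- Against: a β-aryl, fully substituted acceptor with an ortho-methoxy group is a poorly reactive and poorly selective case for copper-catalysed methyl addition, and 1,2-addition competes. C-methylation of a hindered enolate beside a new quaternary centre competes with O-methylation. After **A3**, ester and ketone must be reduced, both oxygens activated and a reductive 1,3-closure of C4–C5 carried out, about five steps in a congested setting.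
- Comparison: the chosen route gives a more reactive key-step substrate and a much shorter end game, at the price of a directed cyclopropanation.

**Alternative 3: C1–C6 bond by carbenoid C–H insertion.**
- Disconnection: C1–C6. The α-diazo β-keto ester **A6** carries a preformed tertiary benzylic stereocentre.
- Forward key step: Rh2(OAc)4 (divalent rhodium) gives a carbenoid at C6 that inserts into the C1–H bond with retention, closing cyclopentanone **A5**.
- For: 1,5-insertion into an electron-rich tertiary benzylic C–H bond is a favourable case. Retention lets the quaternary centre inherit its purity from a tertiary one, which is easier to make. On robustness of the enantiomeric purity this plan may be stronger than the chosen one.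
- Against: the carbenoid sits near an electron-rich anisole ring, so aromatic cycloaddition and attack at the methoxy oxygen compete, and the C–H bond is shielded by the ortho substituent. **A5** still lacks the C6 methyl group; methylation would lead to **A3**, so the long end game of Alternative 2 is inherited. The diazo precursor needs its own asymmetric step and chain assembly.
- Comparison: the chosen route makes the ring and C1 in one catalytic step, three steps from commercial materials, and avoids carbenoid chemoselectivity problems.

Key step: step 4

Assumption: the sense of induction of the chiral acid with **7** cannot be derived from first principles. The (R)-catalyst is written, and its mirror image would be used if a first run shows that it delivers the (R)-ketone.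

## Route

Step 1
Reactants: 1 1-(2-hydroxy-4-methylphenyl)ethanone
Product: 2 1-(2-methoxy-4-methylphenyl)ethanone
Conditions: MeI, K2CO3, acetone, reflux
Reagents that add atoms: iodomethane, CI
Why: Williamson O-methylation of the phenoxide; the carbonate is too weak to enolise the ketone, so alkylation should occur only on oxygen.

Step 2
Reactants: 2 1-(2-methoxy-4-methylphenyl)ethanone; 3 2,4,6-tri(propan-2-yl)benzenesulfonohydrazide
Product: 4 N'-[(1E)-1-(2-methoxy-4-methylphenyl)ethylidene]-2,4,6-tri(propan-2-yl)benzenesulfonohydrazide
Conditions: MeOH, cat. HCl, rt
Reagents that add atoms: none
Why: Acid-catalysed hydrazone condensation; the E isomer, with the sulfonamide nitrogen on the methyl side, is expected and is the one needed for syn deprotonation of the methyl group in the next step.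

Step 3
Reactants: 4 N'-[(1E)-1-(2-methoxy-4-methylphenyl)ethylidene]-2,4,6-tri(propan-2-yl)benzenesulfonohydrazide; 5 cyclobutanone
Product: 7 1-[1-(2-methoxy-4-methylphenyl)ethenyl]cyclobutan-1-ol, via [1-(2-methoxy-4-methylphenyl)ethenyl]lithium 6 (not isolated)
Conditions: n-BuLi (2.2 equiv), THF, −78 → 0 °C; then 5, −78 → −20 °C; aq NH4Cl
Reagents that add atoms: none
Why: Shapiro reaction: deprotonation at N–H and at the methyl group, then loss of sulfinate and N2 on warming, gives vinyllithium 6 with lithium on the aryl-bearing carbon. The triisopropyl-substituted sulfonyl ring cannot be ortho-lithiated and lets the fragmentation run at 0 °C; 1,2-addition to strained cyclobutanone should be fast at −78 °C.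

Step 4
Reactants: 7 1-[1-(2-methoxy-4-methylphenyl)ethenyl]cyclobutan-1-ol
Product: 8 (2S)-2-(2-methoxy-4-methylphenyl)-2-methylcyclopentan-1-one
Conditions: (R)-N-triflylphosphoramide of 3,3'-bis(2,4,6-triisopropylphenyl)-1,1'-bi-2-naphthol (5 mol %), toluene, 4 Å MS, −40 °C
Reagents that add atoms: none
Why: The acid protonates the terminal CH2 of the 1,1-disubstituted alkene in the Markovnikov sense, so positive charge develops at C1, where the 2-methoxy-4-methylphenyl ring stabilises it. While the conjugate base stays hydrogen-bonded to the cyclobutanol OH, one of the two ring CH2 groups on the carbinol carbon shifts to C1, forming C1–C2, and the carbinol carbon becomes the C6 carbonyl; the closest known reaction type is the catalytic enantioselective protio-semipinacol ring expansion of 1-(1-arylvinyl)cyclobutanols to 2-aryl-2-methylcyclopentanones. The five-membered ring is thus not closed end to end but arises by a strain-releasing 1,2-alkyl shift that enlarges the four-membered ring by one carbon. C1 is the only new stereocentre and is set by the catalyst: the chiral phosphoramide anion, in a contact ion pair anchored to the OH, leaves one face of the planar cationic carbon open to the migrating bond. The step needs Markovnikov regiochemistry, which the aryl group secures, and enantioface selection, which the anion secures. It also needs migration to outrun capture by water, elimination or alkene dimerisation; the intramolecular strain-driven shift, the dry non-polar medium and the low temperature favour that. The two candidate migrating groups are enantiotopic, and the product has no hydrogen at C1, so it cannot racemise by enolisation.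

Step 5
Reactants: 8 (2S)-2-(2-methoxy-4-methylphenyl)-2-methylcyclopentan-1-one
Product: 10 (5S)-5-(2-methoxy-4-methylphenyl)-5-methylcyclopent-1-en-1-yl trifluoromethanesulfonate, via potassium enolate 9 (not isolated)
Conditions: KN(SiMe3)2, THF, −78 °C; then PhNTf2, −78 → 0 °C
Reagents that add atoms: N-phenylbis(trifluoromethanesulfonimide), O=S(=O)(N(c1ccccc1)S(=O)(=O)C(F)(F)F)C(F)(F)F
Why: Enolate O-sulfonylation; only C4 carries α-hydrogens, so a single enolate 9 forms and the double bond is fixed between C6 and C4. The quaternary C1 is untouched.

Step 6
Reactants: 10 (5S)-5-(2-methoxy-4-methylphenyl)-5-methylcyclopent-1-en-1-yl trifluoromethanesulfonate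
Product: 11 1-[(1R)-1,2-dimethylcyclopent-2-en-1-yl]-2-methoxy-4-methylbenzene
Conditions: MeMgBr, Fe(acac)3 (10 mol %), THF/NMP, −30 → 0 °C
Reagents that add atoms: methylmagnesium bromide, C[Mg]Br
Why: Iron-catalysed Kumada-type cross-coupling of an alkenyl triflate with a methyl Grignard reagent; it exchanges C6–O for C6–CH3 without moving the double bond. The descriptor changes from S to R only because the substituent priorities at C1 change.

Step 7
Reactants: 11 1-[(1R)-1,2-dimethylcyclopent-2-en-1-yl]-2-methoxy-4-methylbenzene
Product: 12 2-[(1R)-1,2-dimethylcyclopent-2-en-1-yl]-5-methylphenol
Conditions: NaSEt, DMF, 140 °C; aq NH4Cl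
Reagents that add atoms: none
Why: SN2 attack of ethanethiolate on the O-methyl carbon of the aryl methyl ether; the basic medium spares the alkene, which under acidic demethylation would be attacked by the phenol oxygen at C6.

Step 8
Reactants: 12 2-[(1R)-1,2-dimethylcyclopent-2-en-1-yl]-5-methylphenol
Product: 15 2-[(1S,2R,5R)-1,2-dimethylbicyclo[3.1.0]hexan-2-yl]-5-methylphenol, via ethylzinc phenoxide 13 (not isolated), via iodomethylzinc phenoxide 14 (not isolated)
Conditions: Et2Zn, CH2I2, CH2Cl2, 0 °C → rt; aq NH4Cl
Reagents that add atoms: diiodomethane, ICI
Why: Simmons–Smith cyclopropanation in the Furukawa variant: Et2Zn deprotonates the phenol to 13, and zinc–iodine exchange with CH2I2 gives carbenoid 14 bound to the phenoxide oxygen. The CH2 group is then delivered within the molecule to the alkene face on which the aryl ring sits, so C5 should end cis to the aryl group; C4 and C6 are set together by the concerted syn addition.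

Step 9
Reactants: 15 2-[(1S,2R,5R)-1,2-dimethylbicyclo[3.1.0]hexan-2-yl]-5-methylphenol
Product: 16 2,4-dibromo-6-[(1S,2R,5R)-1,2-dimethylbicyclo[3.1.0]hexan-2-yl]-3-methylphenol
Conditions: NBS (2.1 equiv), NaHCO3, MeCN, 0 °C → rt, dark
Reagents that add atoms: N-bromosuccinimide, O=C1CCC(=O)N1Br
Why: Electrophilic aromatic bromination: the OH group activates the free para position and the one free ortho position, while the remaining ring CH is meta to OH and shielded by the bicycle. The bicarbonate buffer, darkness and low temperature are meant to keep acid away from the cyclopropane and radicals away from the benzylic methyl.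

## Compound list

1 | 1-(2-hydroxy-4-methylphenyl)ethanone | CC(=O)c1ccc(C)cc1O | starting material
2 | 1-(2-methoxy-4-methylphenyl)ethanone | COc1cc(C)ccc1C(C)=O | intermediate
3 | 2,4,6-tri(propan-2-yl)benzenesulfonohydrazide | CC(C)c1cc(C(C)C)c(S(=O)(=O)NN)c(C(C)C)c1 | starting material
4 | N'-[(1E)-1-(2-methoxy-4-methylphenyl)ethylidene]-2,4,6-tri(propan-2-yl)benzenesulfonohydrazide | COc1cc(C)ccc1/C(C)=N/NS(=O)(=O)c1c(C(C)C)cc(C(C)C)cc1C(C)C | intermediate
5 | cyclobutanone | O=C1CCC1 | starting material
6 | [1-(2-methoxy-4-methylphenyl)ethenyl]lithium | [Li]C(=C)c1ccc(C)cc1OC | intermediate (not isolated)
7 | 1-[1-(2-methoxy-4-methylphenyl)ethenyl]cyclobutan-1-ol | Cc1ccc(C(=C)C2(O)CCC2)c(OC)c1 | intermediate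
8 | (2S)-2-(2-methoxy-4-methylphenyl)-2-methylcyclopentan-1-one | Cc1ccc([C@]2(C)CCCC2=O)c(OC)c1 | intermediate
9 | potassium (5S)-5-(2-methoxy-4-methylphenyl)-5-methylcyclopent-1-en-1-olate | Cc1ccc([C@]2(C)CCC=C2[O-])c(OC)c1.[K+] | intermediate (not isolated)
10 | (5S)-5-(2-methoxy-4-methylphenyl)-5-methylcyclopent-1-en-1-yl trifluoromethanesulfonate | Cc1ccc([C@]2(C)CCC=C2OS(=O)(=O)C(F)(F)F)c(OC)c1 | intermediate
11 | 1-[(1R)-1,2-dimethylcyclopent-2-en-1-yl]-2-methoxy-4-methylbenzene | Cc1ccc([C@]2(C)CCC=C2C)c(OC)c1 | intermediate
12 | 2-[(1R)-1,2-dimethylcyclopent-2-en-1-yl]-5-methylphenol | Cc1ccc([C@]2(C)CCC=C2C)c(O)c1 | intermediate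
13 | ethylzinc 2-[(1R)-1,2-dimethylcyclopent-2-en-1-yl]-5-methylphenoxide | CC[Zn]Oc1cc(C)ccc1[C@]2(C)CCC=C2C | intermediate (not isolated)
14 | iodomethylzinc 2-[(1R)-1,2-dimethylcyclopent-2-en-1-yl]-5-methylphenoxide | IC[Zn]Oc1cc(C)ccc1[C@]2(C)CCC=C2C | intermediate (not isolated)
15 | 2-[(1S,2R,5R)-1,2-dimethylbicyclo[3.1.0]hexan-2-yl]-5-methylphenol | Cc1ccc([C@]2(C)CC[C@@H]3C[C@@]32C)c(O)c1 | intermediate
16 | 2,4-dibromo-6-[(1S,2R,5R)-1,2-dimethylbicyclo[3.1.0]hexan-2-yl]-3-methylphenol | Cc1c(Br)cc([C@]2(C)CC[C@@H]3C[C@@]32C)c(O)c1Br | target

## Step count and least certain steps

Total: 9 steps. Longest linear sequence: 9 steps, from **1** to **16**.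

**Step 4 (key step).** The most likely failure is weak enantioface discrimination. The 2-methoxy-4-methylphenyl ring stabilises the cation so well that the ion pair may loosen, and the ortho substituent twists the ring out of the alkene plane, which changes how the substrate sits in the catalyst pocket. Capture of the cation by traces of water would also lower conversion. Fallback, from **7** back to **8**: the ring expansion is run with an achiral acid (diphenyl phosphate, CH2Cl2, 0 °C) to give racemic 2-(2-methoxy-4-methylphenyl)-2-methylcyclopentan-1-one F1. The enantiomers are then separated by preparative chromatography on a chiral stationary phase (amylose tris(3,5-dimethylphenylcarbamate), CO2/i-PrOH), and the (S)-enantiomer rejoins the route as **8**. This replaces asymmetric catalysis by resolution and costs half of the material.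

**Step 3.** Proton transfer may win over addition: vinyllithium **6** can be quenched by THF during the warm period, or can enolise cyclobutanone instead of adding to it. Fallback, from **2** back to **7**: the ketone is converted with (PhO)3P/Br2 and Et3N in CH2Cl2 into 1-(1-bromoethenyl)-2-methoxy-4-methylbenzene F2. Its Grignard reagent (Mg, THF), transmetallated with CeCl3, is added to **5** to give **7**. The nucleophile then comes from an isolated vinyl bromide and not from a hydrazone fragmentation, and the organocerium species is far less basic.

**Step 6.** Oxidative addition at the neopentyl-type enol triflate may be slow enough that MeMgBr attacks sulfur instead, cleaving the S–O bond and returning the enolate of **8**. Fallback, from **8** back to **11**: MeLi/CeCl3 (THF, −78 °C) adds to the ketone to give (2S)-2-(2-methoxy-4-methylphenyl)-1,2-dimethylcyclopentan-1-ol F3 as a mixture of carbinol epimers, which is dehydrated with SOCl2/pyridine at 0 °C to **11**. Elimination toward the methyl group is the competing pathway, and the basic medium is chosen to avoid a free cation next to C1.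

**Step 8.** Zinc iodide formed in the reaction may promote attack of the phenol oxygen on C6, either on the alkene before methylene transfer or on the product with opening of the C5–C6 bond. Transfer to the hindered trisubstituted alkene may also be slow. Fallback, from **11** back to **15**: steps 7 and 8 are exchanged. Methyl ether **11** is cyclopropanated with Et2Zn/CH2I2/CF3CO2H in CH2Cl2, with the ether oxygen as the coordinating group, to give 1-[(1S,2R,5R)-1,2-dimethylbicyclo[3.1.0]hexan-2-yl]-2-methoxy-4-methylbenzene F4. F4 is then demethylated with NaSEt in DMF to **15**. No nucleophilic OH is present during the Lewis-acidic step; the price is weaker direction by a neutral ether, so the facial outcome would have to be checked.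

**Step 9.** Traces of HBr may trigger opening of the cyclopropane by the neighbouring OH. The second bromination, at the position between OH and CH3, may stall, or forcing it may lead to ipso attack and a dienone. Fallback, from **15** back to **16**: the two C–Br bonds are made separately. A buffered tribromide salt (Bu4NBr3, CaCO3, CH2Cl2/MeOH) should give the para-bromide 4-bromo-2-[(1S,2R,5R)-1,2-dimethylbicyclo[3.1.0]hexan-2-yl]-5-methylphenol F5, which is isolated. The ortho bromine is then delivered by NBS with i-Pr2NH in CH2Cl2 at 0 °C, where the amine carries the bromine to the hydrogen-bonded phenol under basic conditions, giving **16**.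

## Further compounds

F1 | step 4 | rac-2-(2-methoxy-4-methylphenyl)-2-methylcyclopentan-1-one | Cc1ccc(C2(C)CCCC2=O)c(OC)c1
F2 | step 3 | 1-(1-bromoethenyl)-2-methoxy-4-methylbenzene | C=C(Br)c1ccc(C)cc1OC
F3 | step 6 | (2S)-2-(2-methoxy-4-methylphenyl)-1,2-dimethylcyclopentan-1-ol (both C1 epimers) | Cc1ccc([C@]2(C)CCCC2(C)O)c(OC)c1
F4 | step 8 | 1-[(1S,2R,5R)-1,2-dimethylbicyclo[3.1.0]hexan-2-yl]-2-methoxy-4-methylbenzene | Cc1ccc([C@]2(C)CC[C@@H]3C[C@@]32C)c(OC)c1
F5 | step 9 | 4-bromo-2-[(1S,2R,5R)-1,2-dimethylbicyclo[3.1.0]hexan-2-yl]-5-methylphenol | Cc1cc(O)c([C@]2(C)CC[C@@H]3C[C@@]32C)cc1Br
A1 | alternative 1 | ethyl (1R,2S,5R)-2-(2-methoxy-4-methylphenyl)-2-methylbicyclo[3.1.0]hexane-1-carboxylate | Cc1ccc([C@]2(C)CC[C@@H]3C[C@@]32C(=O)OCC)c(OC)c1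
A2 | alternative 1 | ethyl (3S)-2-diazo-3-(2-methoxy-4-methylphenyl)-3-methylhept-6-enoate | Cc1ccc([C@](C)(CCC=C)C(=[N+]=[N-])C(=O)OCC)c(OC)c1
A3 | alternative 2 | methyl (1R,2S)-2-(2-methoxy-4-methylphenyl)-1,2-dimethyl-5-oxocyclopentane-1-carboxylate | Cc1ccc([C@]2(C)CCC(=O)[C@]2(C)C(=O)OC)c(OC)c1
A4 | alternative 2 | methyl 2-(2-methoxy-4-methylphenyl)-5-oxocyclopent-1-ene-1-carboxylate | COC(=O)C1=C(c2ccc(C)cc2OC)CCC1=O
A5 | alternative 3 | methyl (2R)-2-(2-methoxy-4-methylphenyl)-2-methyl-5-oxocyclopentane-1-carboxylate | Cc1ccc([C@]2(C)CCC(=O)C2C(=O)OC)c(OC)c1
A6 | alternative 3 | methyl (6R)-2-diazo-6-(2-methoxy-4-methylphenyl)-3-oxoheptanoate | Cc1ccc([C@H](C)CCC(=O)C(=[N+]=[N-])C(=O)OC)c(OC)c1
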